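Race the clocks.

    starting material + enzyme ⇌ starting complex (K1 = 55 M⁻¹, k1 = 6.05 × 10⁶ M⁻¹ s⁻¹)
    second substrate + starting complex ⇌ ternary complex (K2 = 79 M⁻¹, k2 = 1.63 × 10⁶ M⁻¹ s⁻¹)
    ternary complex → enzyme + product (k3 = 1550 s⁻¹)
    starting material ⇌ dormant form (K4 = 16.4, k4 = 0.00799 s⁻¹)
    enzyme + added ligand ⇌ idle complex, settled at all times (K5 = 4.4 × 10⁶ M⁻¹)

| setting | alpha | gamma | beta | zeta |
|---|---|---|---|---|
| starting material | 0.017 M | 0.017 M | 0.017 M (fed, over 3.00 min) | 0.017 M |
| second substrate | 1.05 equiv | 1.05 equiv (fed, over 3.00 min) | 1.05 equiv | 1.05 equiv |
| enzyme | 7.7 × 10⁻⁴ mol% | 7.7 × 10⁻⁴ mol% | 7.7 × 10⁻⁴ mol% | 7.7 × 10⁻⁴ mol% |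
| added ligand | 0.24 µM | 0.24 µM | 0.24 µM | 0.24 µM |
| remark | a single well-mixed tank run continuously and read at steady state, 3.0 min in it on average | a stirred flask in which second substrate is dosed at a steady rate over 3.00 min without added volume, worked up at 3.0 min | all but starting material at the start; starting material goes in evenly over 3.00 min, the run ends at 3.0 min | a closed flask charged with all of it at once and left for 3.0 min |
| time |  | 3.0 min | 3.0 min | 3.0 min |

1. the set-up with the highest amount of product at the outlet or at the end, in percent of the starting material put in ("none" if the first two lie within 2 percentage points) (alpha / gamma / beta / zeta / none)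
2. amount of product at the outlet or at the end, in percent of the starting material put in, alpha
3. amount of product at the outlet or at the end, in percent of the starting material put in, gamma
4. amount of product at the outlet or at the end, in percent of the starting material put in, beta
5. amount of product at the outlet or at the end, in percent of the starting material put in, zeta

- the stated concentrations are those of everything mixed, before any reaction; amounts are the same in each set-up
- the feed brings no volume worth counting
- run time (gamma): 3.0 min

- Start with zeta, the closed flask charged at once. The starting complex lets go in 9.09 × 10⁻⁶ s and the ternary complex falls back in 4.85 × 10⁻⁵ s, but the ternary complex takes 6.45 × 10⁻⁴ s to yield product. Step 3 is therefore the rate-limiting step, and you may hold the enzyme's forms at balance.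
- Count those forms against free enzyme at the charge in zeta: starting complex 0.935, ternary complex 1.32, idle complex 1.1. So 30.6 % of the catalyst stands in the ternary complex.
- That gives zeta a product rate constant of 0.219 min⁻¹ at the charge, which is a product clock of 4.57 min. The dormant clock is 2.09 min. The way back takes 34.2 min, far longer than the run, so I drop it.
- First way, for zeta: the opening rate held for the whole run gives 65.7 % of the charge as product.
- Second way, for zeta: use the race share, the fraction of departing starting material that becomes product rather than dormant form, reckoned at the charged amounts. It is 31.4 %.
- The two ways part, and the first one cheats: it keeps the charge standing, yet starting material lasts 1.43 min on both clocks together, shorter than the run. I commit to the second: 12.3 % left in zeta, and 27.5 % product.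
- The forecast gives alpha 25.8 %, gamma 16.5 %, beta 24.5 % and zeta 31.5 %, and names zeta best, on the ground that “product formation races the first-order loss of starting material to the dormant form”. My zeta figure stands lower than its figure.
- The simulation gives alpha 25.7 %, gamma 16.5 %, beta 24.2 % and zeta 31.4 %, with zeta best. Zeta ends with 12.3 % of its starting material and 31.4 % product, where my race share of 31.4 % gave 27.5 % product. Zeta is not at rest at 3.0 min: by 30.0 min its product reads 50.9 %, starting material 1.92 %, and dormant form has fallen from 56.3 % to 47.1 %. Striking the way back leaves gamma at 16.0 % against 16.5 %.
- Now take the neighbour of zeta charged at 0.0068 M, with equivalents, loadings and added ligand held. Its ternary share is 7.99 %, so its race share drops to 10.7 %, below the 31.4 % of zeta, and I reckon 8.53 % product. The simulation gives 8.87 %.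

(The rate constants are those of an exercise; the flask was simulated.)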